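**Retrosynthetic overview**

1. The strategy rests on ring B (the 8-linked 7-methoxycoumarin): O7 and the styryl carbon on C8 are neighbours, and C8 is flanked by the lactone oxygen on C8a, so a 7,8-aryne of the coumarin can take up an aldehyde oxygen at C7 and the aldehyde carbon at C8.
2. The last cut is O7–CH3 of ring B; before it, C7–O and C8–CH= are cut together (aryne 18 plus aldehyde 11, then benzoxete, ortho-quinone methide and 1,5-hydrogen shift to the E alkene).
3. Aldehyde 11 comes by one-carbon homologation of 9, the endo adduct of a catalyst-controlled Diels–Alder reaction of aryl diene 7 with methacrolein (ring C and both stereocentres in one step).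
4. Diene 7 comes from Suzuki coupling of 6-bromo-7-methoxycoumarin 3 (ring A by Pechmann condensation) with dienylboronate 6; aryne precursor 17 comes from 7-hydroxycoumarin by 8-iodination, O-silylation, retro-Brook shift and triflation.
5. Ring order: pyranone of ring A, then ring C; ring B is bought intact and joined last.

Key step: step 11

Remark on the chemistry: ring A is the 6-linked coumarin, ring B the 8-linked coumarin, ring C the cyclohexene. The SMILES is read as (1S,2S) on ring C (C1 quaternary, C2 aryl-bearing), with the ring A aryl group cis to the styryl arm and trans to the quaternary methyl.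

**Route**

Step 1
Reactants: 1 4-bromoresorcinol (4-bromobenzene-1,3-diol)
Product: 2 6-bromo-7-hydroxy-2H-chromen-2-one
Conditions: DL-malic acid, conc. H2SO4, 110 °C
Reagents that add atoms: DL-malic acid, OC(CC(=O)O)C(=O)O
Why: Pechmann condensation, in which malic acid loses CO and water to formylacetic acid, which attacks the ring carbon para to one hydroxyl and ortho to the other and lactonises, so that bromine ends at C6 and the free hydroxyl at C7.

Step 2
Reactants: 2 6-bromo-7-hydroxy-2H-chromen-2-one
Product: 3 6-bromo-7-methoxy-2H-chromen-2-one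
Conditions: MeI, K2CO3, acetone, reflux
Reagents that add atoms: iodomethane, CI
Why: Williamson O-methylation of the acidic 7-hydroxyl, with the lactone inert to K2CO3 in acetone.

Step 3
Reactants: 4 2-methylbut-1-en-3-yne; 5 pinacolborane (4,4,5,5-tetramethyl-1,3,2-dioxaborolane)
Product: 6 (E)-4,4,5,5-tetramethyl-2-(3-methylbuta-1,3-dien-1-yl)-1,3,2-dioxaborolane
Conditions: Cp2Zr(H)Cl (5 mol%), Et3N (10 mol%), neat, sealed tube, 60 °C
Reagents that add atoms: none
Why: Zirconium-catalysed syn hydroboration of the terminal alkyne should place boron on the terminal carbon and give the E alkenylboronate, the 1,1-disubstituted alkene being left alone.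

Step 4
Reactants: 3 6-bromo-7-methoxy-2H-chromen-2-one; 6 (E)-4,4,5,5-tetramethyl-2-(3-methylbuta-1,3-dien-1-yl)-1,3,2-dioxaborolane
Product: 7 7-methoxy-6-[(1E)-3-methylbuta-1,3-dien-1-yl]-2H-chromen-2-one
Conditions: Pd(dppf)Cl2 (5 mol%), K2CO3, dioxane/H2O 5:1, 80 °C; dilute HCl wash; product kept cold and used at once
Reagents that add atoms: none
Why: Suzuki–Miyaura coupling of the aryl bromide with the alkenylboronate proceeds with retention of the E geometry, and the acidic wash re-closes any lactone opened by the aqueous base.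

Step 5
Reactants: 7 7-methoxy-6-[(1E)-3-methylbuta-1,3-dien-1-yl]-2H-chromen-2-one; 8 methacrolein (2-methylprop-2-enal)
Product: 9 (1R,2R)-2-(7-methoxy-2-oxo-2H-chromen-6-yl)-1,4-dimethylcyclohex-3-ene-1-carbaldehyde
Conditions: (R)-1-(2-methylphenyl)-3,3-diphenyltetrahydro-1H,3H-pyrrolo[1,2-c][1,3,2]oxazaborole (20 mol%), Tf2NH (18 mol%), methacrolein (3 equiv), CH2Cl2, −78 to −40 °C
Reagents that add atoms: none
Why: Oxazaborolidinium-catalysed Diels–Alder reaction in which the aryl group on C1 and the methyl on C3 of the diene both send the unsubstituted diene terminus to the β-carbon of methacrolein, the endo transition state puts CHO cis to the aryl group, and the (R)-catalyst, which holds s-trans methacrolein through boron and a formyl C–H···O contact and covers one face with a phenyl group, should leave the Si face of the α-carbon open, so that the quaternary centre forms as R and, through the endo mode, the aryl-bearing centre as R.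

Step 6
Reactants: 9 (1R,2R)-2-(7-methoxy-2-oxo-2H-chromen-6-yl)-1,4-dimethylcyclohex-3-ene-1-carbaldehyde
Product: 10 7-methoxy-6-[(1S,6R)-6-(2-methoxyethenyl)-3,6-dimethylcyclohex-2-en-1-yl]-2H-chromen-2-one (E/Z mixture)
Conditions: Ph3P(CH2OMe)Cl (1.6 equiv), KN(SiMe3)2 (1.5 equiv), THF, −78 to 0 °C
Reagents that add atoms: (methoxymethyl)triphenylphosphonium chloride, COC[P+](c1ccccc1)(c1ccccc1)c1ccccc1.[Cl-]
Why: Wittig reaction of the preformed methoxymethylene ylide with the aldehyde, which is far more electrophilic than the lactone carbonyl and has no α-hydrogen, so the quaternary centre cannot epimerise and the enol ether geometry is of no consequence.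

Step 7
Reactants: 10 7-methoxy-6-[(1S,6R)-6-(2-methoxyethenyl)-3,6-dimethylcyclohex-2-en-1-yl]-2H-chromen-2-one
Product: 11 2-[(1S,2S)-2-(7-methoxy-2-oxo-2H-chromen-6-yl)-1,4-dimethylcyclohex-3-en-1-yl]acetaldehyde
Conditions: 2 M HCl, THF, 25 °C
Reagents that add atoms: water, O
Why: Acid hydrolysis of the enol ether gives the homologated aldehyde, and neither stereocentre is enolisable, so both are carried through unchanged.

Step 8
Reactants: 12 7-hydroxy-2H-chromen-2-one (7-hydroxycoumarin)
Product: 13 7-hydroxy-8-iodo-2H-chromen-2-one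
Conditions: I2, KI, 20% aq NH3, 25 °C; then dilute H2SO4
Reagents that add atoms: iodine, II
Why: Electrophilic iodination of the phenoxide at C8, the most nucleophilic ring position, which lies ortho to O7 and between two oxygen-bearing carbons.

Step 9
Reactants: 13 7-hydroxy-8-iodo-2H-chromen-2-one
Product: 14 8-iodo-7-(trimethylsilyloxy)-2H-chromen-2-one
Conditions: (Me3Si)2NH, THF, 70 °C; evaporated and used crude
Reagents that add atoms: hexamethyldisilazane, C[Si](C)(C)N[Si](C)(C)C
Why: O-Silylation of the phenol by silyl transfer from the disilazane, with ammonia as the only by-product.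

Step 10
Reactants: 14 8-iodo-7-(trimethylsilyloxy)-2H-chromen-2-one
Product: 17 2-oxo-8-(trimethylsilyl)-2H-chromen-7-yl trifluoromethanesulfonate, via 8-lithio silyl ether 15 (not isolated), via lithium phenoxide 16 (not isolated)
Conditions: n-BuLi (1.05 equiv), THF, −100 °C, 20 min; Tf2O, −100 to −78 °C
Reagents that add atoms: trifluoromethanesulfonic anhydride, O=S(=O)(OS(=O)(=O)C(F)(F)F)C(F)(F)F
Why: Iodine–lithium exchange at −100 °C should outrun addition to the lactone, the aryllithium 15 takes the silyl group from the neighbouring oxygen (retro-Brook 1,3-shift), and the lithium phenoxide 16 is triflated on oxygen.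

Step 11
Reactants: 11 2-[(1S,2S)-2-(7-methoxy-2-oxo-2H-chromen-6-yl)-1,4-dimethylcyclohex-3-en-1-yl]acetaldehyde; 17 2-oxo-8-(trimethylsilyl)-2H-chromen-7-yl trifluoromethanesulfonate
Product: 21 7-hydroxy-8-[(E)-2-[(1S,2S)-2-(7-methoxy-2-oxo-2H-chromen-6-yl)-1,4-dimethylcyclohex-3-en-1-yl]ethenyl]-2H-chromen-2-one, via 7,8-didehydrocoumarin 18 (not isolated), via benzoxete 19 (not isolated), via ortho-quinone methide 20 (not isolated)
Conditions: 11 (2 equiv, excess recovered), 17 (1 equiv), Bu4N[Ph3SiF2] (1.1 equiv, added over 6 h), THF, 25 °C; then aq NH4Cl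
Reagents that add atoms: none
Why: Proposed new method: fluoride removes the silyl group of 17 and triflate leaves, giving aryne 18; the carbonyl oxygen of 11 adds to C7 and the aryl anion at C8 collapses onto the oxocarbenium carbon, a stepwise [2+2] that makes the C7–O and C8–C bonds in benzoxete 19. The oxete is the only ring closed (by collapse of the 1,4-zwitterion); it reopens by four-electron electrocyclic ring opening to ortho-quinone methide 20, and a [1,5]-hydrogen shift from the CH2 group beside the quaternary carbon to oxygen restores the arene and leaves the conjugated alkene, while an ortho-quinone methide isomer with the side chain turned away from the carbonyl can re-close and reopen. The closest known reactions are the insertion of arynes into the C=O bond of formamides and aldehydes through benzoxetes and ortho-quinone methides, and the tautomerisation of alkyl-substituted ortho-quinone methides to ortho-alkenylphenols. No stereocentre is created and the two existing ones carry no acidic hydrogen; the E geometry follows from a hydrogen-shift transition state that keeps the quaternary carbon away from the arene. The regiochemistry needed (oxygen at C7, carbon at C8) is secured by the lactone oxygen on C8a, which makes C7 the electrophilic aryne terminus and stabilises negative charge developing at C8. The alkene can form in one position only because the next carbon is quaternary, and slow addition of a stoichiometric fluoride source keeps aryne and phenoxide concentrations low, which should hold back O-arylation of 21 and aryne trapping of 20.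

Step 12
Reactants: 21 7-hydroxy-8-[(E)-2-[(1S,2S)-2-(7-methoxy-2-oxo-2H-chromen-6-yl)-1,4-dimethylcyclohex-3-en-1-yl]ethenyl]-2H-chromen-2-one
Product: 22 7-methoxy-8-[(E)-2-[(1S,2S)-2-(7-methoxy-2-oxo-2H-chromen-6-yl)-1,4-dimethylcyclohex-3-en-1-yl]ethenyl]-2H-chromen-2-one
Conditions: MeI, K2CO3, acetone, 40 °C
Reagents that add atoms: iodomethane, CI
Why: Williamson O-methylation of the single free phenol, which touches neither the alkenes nor the stereocentres.

**Compound list**

1 | 4-bromoresorcinol | Oc1ccc(Br)c(O)c1 | starting material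
2 | 6-bromo-7-hydroxy-2H-chromen-2-one | O=c1ccc2cc(Br)c(O)cc2o1 | intermediate
3 | 6-bromo-7-methoxy-2H-chromen-2-one | COc1cc2oc(=O)ccc2cc1Br | intermediate
4 | 2-methylbut-1-en-3-yne | C=C(C)C#C | starting material
5 | pinacolborane | CC1(C)OBOC1(C)C | starting material
6 | (E)-4,4,5,5-tetramethyl-2-(3-methylbuta-1,3-dien-1-yl)-1,3,2-dioxaborolane | CC(=C)/C=C/B1OC(C)(C)C(C)(C)O1 | intermediate
7 | 7-methoxy-6-[(1E)-3-methylbuta-1,3-dien-1-yl]-2H-chromen-2-one | COc1cc2oc(=O)ccc2cc1/C=C/C(C)=C | intermediate
8 | methacrolein | CC(=C)C=O | starting material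
9 | (1R,2R)-2-(7-methoxy-2-oxo-2H-chromen-6-yl)-1,4-dimethylcyclohex-3-ene-1-carbaldehyde (CHO cis to aryl) | COc1cc2oc(=O)ccc2cc1[C@H]1C=C(C)CC[C@@]1(C)C=O | intermediate
10 | 7-methoxy-6-[(1S,6R)-6-(2-methoxyethenyl)-3,6-dimethylcyclohex-2-en-1-yl]-2H-chromen-2-one (E/Z mixture) | COc1cc2oc(=O)ccc2cc1[C@H]1C=C(C)CC[C@@]1(C)C=COC | intermediate
11 | 2-[(1S,2S)-2-(7-methoxy-2-oxo-2H-chromen-6-yl)-1,4-dimethylcyclohex-3-en-1-yl]acetaldehyde | COc1cc2oc(=O)ccc2cc1[C@H]1C=C(C)CC[C@@]1(C)CC=O | intermediate
12 | 7-hydroxy-2H-chromen-2-one | O=c1ccc2ccc(O)cc2o1 | starting material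
13 | 7-hydroxy-8-iodo-2H-chromen-2-one | O=c1ccc2ccc(O)c(I)c2o1 | intermediate
14 | 8-iodo-7-(trimethylsilyloxy)-2H-chromen-2-one | C[Si](C)(C)Oc1ccc2ccc(=O)oc2c1I | intermediate
15 | 8-lithio-7-(trimethylsilyloxy)-2H-chromen-2-one | [Li]c1c(O[Si](C)(C)C)ccc2ccc(=O)oc12 | intermediate (not isolated)
16 | lithium 2-oxo-8-(trimethylsilyl)-2H-chromen-7-olate | [Li+].[O-]c1ccc2ccc(=O)oc2c1[Si](C)(C)C | intermediate (not isolated)
17 | 2-oxo-8-(trimethylsilyl)-2H-chromen-7-yl trifluoromethanesulfonate | C[Si](C)(C)c1c(OS(=O)(=O)C(F)(F)F)ccc2ccc(=O)oc12 | intermediate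
18 | 7,8-didehydro-2H-chromen-2-one (coumarin 7,8-aryne) | O=C1C=CC2=C(O1)C#CC=C2 | intermediate (not isolated)
19 | benzoxete from 18 and 11 (oxete fused at C7–C8 of ring B, O on C7, CH carrying the CH2–ring C arm on C8; epimers at the oxete CH) | COc1cc2oc(=O)ccc2cc1[C@H]1C=C(C)CC[C@@]1(C)CC1Oc2ccc3ccc(=O)oc3c21 | intermediate (not isolated)
20 | ortho-quinone methide (ring B with C7=O and C8=CH–CH2–ring C arm) | COc1cc2oc(=O)ccc2cc1[C@H]1C=C(C)CC[C@@]1(C)CC=C1C(=O)C=CC2=C1OC(=O)C=C2 | intermediate (not isolated)
21 | 7-hydroxy-8-[(E)-2-[(1S,2S)-2-(7-methoxy-2-oxo-2H-chromen-6-yl)-1,4-dimethylcyclohex-3-en-1-yl]ethenyl]-2H-chromen-2-one | COc1cc2oc(=O)ccc2cc1[C@H]1C=C(C)CC[C@@]1(C)/C=C/c1c(O)ccc2ccc(=O)oc12 | intermediate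
22 | 7-methoxy-8-[(E)-2-[(1S,2S)-2-(7-methoxy-2-oxo-2H-chromen-6-yl)-1,4-dimethylcyclohex-3-en-1-yl]ethenyl]-2H-chromen-2-one | COc1cc2oc(=O)ccc2cc1[C@H]1C=C(C)CC[C@@]1(C)/C=C/c1c(OC)ccc2ccc(=O)oc12 | target

**Step count**

Total: 12 steps. Longest linear sequence: 8 steps (steps 1, 2, 4, 5, 6, 7, 11, 12).

**Steps most likely to fail**

Step 11. The weakly nucleophilic aliphatic aldehyde may capture the aryne too slowly. The aryne could then oligomerise or undergo an ene reaction with the ring C alkene, fluoride could trigger aldol condensation of the aldehyde, or the product phenol could be arylated. The fallback uses known chemistry and sets out from 9 and 13. Aldehyde 9 is methylenated with Ph3PCH3Br and KN(SiMe3)2 in THF to the vinyl compound 6-[(1S,6S)-6-ethenyl-3,6-dimethylcyclohex-2-en-1-yl]-7-methoxy-2H-chromen-2-one F1. Phenol 13 is methylated with MeI and K2CO3 to 8-iodo-7-methoxy-2H-chromen-2-one F2. A Heck reaction of F2 with F1 (palladium diacetate, P(o-tol)3, Et3N, DMF, 90 °C) then joins the aryl group to the terminal alkene carbon. Because the other neighbour of the internal carbon is quaternary, β-hydride elimination can give only the E styryl alkene. The fallback comes back to the route at target 22.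

Step 5. The Lewis-basic lactone carbonyl of 7 may bind the catalyst, or the acid may oligomerise the electron-rich aryl diene, which would lower conversion, endo selectivity or enantioselectivity. The fallback sets out from 7 and 8. A Diels–Alder reaction promoted by EtAlCl2 (CH2Cl2, −78 to −20 °C) should give the racemic endo adduct rac-9 F3. Condensation with (1R,2R)-N,N′-dimethyl-1,2-diphenylethane-1,2-diamine (4 Å sieves, Et2O, 25 °C) gives two diastereomeric imidazolidines, which have no new stereocentre at the aminal carbon: the aminal of (1R,2R)-9 F4 and the aminal of (1S,2S)-9 F5. These are separated by chromatography on base-washed silica or by crystallisation. Hydrolysis of F4 with 0.5 M HCl in Et2O releases the diamine and returns the route to 9.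

Step 10. Butyllithium may add to the lactone carbonyl or to C4 in competition with iodine–lithium exchange, and the aryllithium may attack a second molecule before the silyl shift. The fallback avoids organolithium reagents and sets out from 13. The phenol is protected with 4-methoxybenzyl chloride and K2CO3 in DMF as 8-iodo-7-[(4-methoxyphenyl)methoxy]-2H-chromen-2-one F6. Palladium-catalysed silylation with Me3SiSiMe3 (Pd2(dba)3, 2-(di-tert-butylphosphino)biphenyl, KF, DMPU with a trace of water, 100 °C) gives 7-[(4-methoxyphenyl)methoxy]-8-(trimethylsilyl)-2H-chromen-2-one F7. Oxidative removal of the benzyl group with DDQ in CH2Cl2/H2O gives 7-hydroxy-8-(trimethylsilyl)-2H-chromen-2-one F8 without acid, which avoids protodesilylation. Triflation with Tf2O and pyridine in CH2Cl2 at 0 °C returns the route to 17.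

**Further compounds**

F1 | step 11 | 6-[(1S,6S)-6-ethenyl-3,6-dimethylcyclohex-2-en-1-yl]-7-methoxy-2H-chromen-2-one | COc1cc2oc(=O)ccc2cc1[C@H]1C=C(C)CC[C@@]1(C)C=C
F2 | step 11 | 8-iodo-7-methoxy-2H-chromen-2-one | COc1ccc2ccc(=O)oc2c1I
F3 | step 5 | rac-9, racemic (1R*,2R*)-2-(7-methoxy-2-oxo-2H-chromen-6-yl)-1,4-dimethylcyclohex-3-ene-1-carbaldehyde | COc1cc2oc(=O)ccc2cc1[C@H]1C=C(C)CC[C@@]1(C)C=O.COc1cc2oc(=O)ccc2cc1[C@@H]1C=C(C)CC[C@]1(C)C=O
F4 | step 5 | (4R,5R)-1,3-dimethyl-4,5-diphenylimidazolidine aminal of (1R,2R)-9 | CN1[C@H](c2ccccc2)[C@@H](c2ccccc2)N(C)C1[C@]1(C)CCC(C)=C[C@@H]1c1cc2ccc(=O)oc2cc1OC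
F5 | step 5 | (4R,5R)-1,3-dimethyl-4,5-diphenylimidazolidine aminal of (1S,2S)-9 | CN1[C@H](c2ccccc2)[C@@H](c2ccccc2)N(C)C1[C@@]1(C)CCC(C)=C[C@H]1c1cc2ccc(=O)oc2cc1OC
F6 | step 10 | 8-iodo-7-[(4-methoxyphenyl)methoxy]-2H-chromen-2-one | COc1ccc(COc2ccc3ccc(=O)oc3c2I)cc1
F7 | step 10 | 7-[(4-methoxyphenyl)methoxy]-8-(trimethylsilyl)-2H-chromen-2-one | COc1ccc(COc2ccc3ccc(=O)oc3c2[Si](C)(C)C)cc1
F8 | step 10 | 7-hydroxy-8-(trimethylsilyl)-2H-chromen-2-one | C[Si](C)(C)c1c(O)ccc2ccc(=O)oc12
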